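The route rests on cutting the C4–C5 and C9–C10 bonds, which unzips rings A and B to an achiral neryl-substituted acetoacetate. The feature exploited is the cis A/B fusion (H-5 and the C10 methyl on one face) flanked by the tetrasubstituted C8=C9 alkene of ring B. Anti addition across a Z C5=C10 olefin writes that cis relationship, and a β-keto ester terminator leaves oxygen at C8 to pin the alkene. One chiral-acid-catalysed, proton-initiated bicyclisation therefore closes both rings and sets C5 and C10 together. The side chain is then joined by B-alkyl Suzuki coupling (C12–C13), and the butenolide arrives through a phosphonate olefination (C15=C16).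

Key step: step 3

Assumption: positions are numbered labdane-style (decalin C1–C10 with C4 = CMe2, C5/C10 = ring fusion, C8=C9 = ring alkene; chain C11–C16 from C9 to the butenolide). The sense of induction of the chiral acid cannot be predicted, so the antipode giving (5R,10S) is chosen in a first screen, both being accessible from (R)- or (S)-BINOL.

Step 1
Reactants: 1 nerol
Product: 2 neryl bromide, (2Z)-1-bromo-3,7-dimethylocta-2,6-diene
Conditions: PBr3 (0.4 equiv), Et2O, −10 °C; aqueous wash, used crude at once
Reagents that add atoms: phosphorus tribromide, BrP(Br)Br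
Why: Bromination of a primary allylic alcohol through its phosphite ester (SN2 at carbon) runs cold and without a free carbocation, so the Z-trisubstituted alkene should be retained if the labile bromide is used immediately.

Step 2
Reactants: 2 neryl bromide; 3 methyl acetoacetate
Product: 5 methyl (6Z)-7,11-dimethyl-3-oxododeca-6,10-dienoate, via acetoacetate dianion 4 (not isolated)
Conditions: NaH, THF, 0 °C; n-BuLi, 0 °C; then 2, 0 °C to rt; cold 1 M HCl quench
Reagents that add atoms: none
Why: γ-Alkylation of an acetoacetate dianion: the terminal, more basic carbanion displaces the primary allylic bromide by SN2, which lengthens the chain at the methyl terminus only and leaves the Z alkene untouched.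

Step 3
Reactants: 5 methyl (6Z)-7,11-dimethyl-3-oxododeca-6,10-dienoate
Product: 6 cis-fused bicyclic β-keto ester methyl (4aR,8aS)-2-hydroxy-5,5,8a-trimethyl-3,4,4a,5,6,7,8,8a-octahydronaphthalene-1-carboxylate (enol form; 5R,10S; in equilibrium with the C9-epimeric keto forms)
Conditions: confined BINOL-derived imidodiphosphorimidate Brønsted acid (5 mol %), (CF3)3COH, −10 °C (CH2Cl2 co-solvent if colder)
Reagents that add atoms: none
Why: Proposed new method: the strongly acidic, confined chiral acid protonates C3 of the terminal trisubstituted alkene of chair–chair folded 5, C5 of the Z alkene traps the developing tertiary C4 cation and the enol carbon C9 traps the tertiary C10 cation, so that C4–C5 and C9–C10 form in one (near-)concerted anti addition. The closest known reaction types are the tin(IV) chloride-mediated racemic C-cyclisation of prenylogous acetoacetates to bicyclic β-keto esters and the imidodiphosphorimidate-catalysed, proton-initiated bicyclisation of acyclic terpene alcohols in fluorinated alcohols; new is the carbon terminator under asymmetric Brønsted acid catalysis on a Z olefin. Ring A closes by 6-endo attack of the C5=C10 π bond on C4, ring B by a 6-(enol-endo) C-alkylation of the keto ester enol by C10. The relative configuration of C5 and C10 is dictated by the Z geometry, since anti addition leaves H-5 and the C10 methyl on one face (cis fusion), and the absolute configuration (5R,10S) by the chiral anion, which admits only one folded conformer and hence one alkene face to protonation; C9 is transient. The step needs enantioface selection, faithful Z-to-cis transfer and C- over O-capture: only tertiary cations are involved, the hydrogen-bonding fluorinated medium favours a concerted course, the keto ester offers the catalyst a binding handle, and capture by the ketone oxygen gives a tertiary enol ether that the acid can reopen, so material should drain to the C–C bonded product.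

Step 4
Reactants: 6 cis-fused bicyclic β-keto ester
Product: 8 enol triflate methyl (4aR,8aS)-5,5,8a-trimethyl-2-(trifluoromethylsulfonyloxy)-3,4,4a,5,6,7,8,8a-octahydronaphthalene-1-carboxylate, via sodium enolate 7 (not isolated)
Conditions: NaH, Et2O, 0 °C; Tf2O, −78 to 0 °C
Reagents that add atoms: triflic anhydride, O=S(=O)(OS(=O)(=O)C(F)(F)F)C(F)(F)F
Why: Enol triflate formation by O-sulfonylation of the sodium enolate of a cyclic β-keto ester, which erases the irrelevant C9 centre and places the double bond irreversibly between C8 and C9.

Step 5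
Reactants: 8 enol triflate
Product: 9 methyl (4aR,8aS)-2,5,5,8a-tetramethyl-3,4,4a,5,6,7,8,8a-octahydronaphthalene-1-carboxylate
Conditions: MeMgBr (1.4 equiv), Fe(acac)3 (5 mol %), THF–NMP, −30 °C
Reagents that add atoms: methylmagnesium bromide, C[Mg]Br
Why: Iron-catalysed Kumada-type cross-coupling of an electron-poor alkenyl triflate with a methyl Grignard reagent outruns addition to the hindered ester at low temperature and exchanges OTf for the C8 methyl group without moving the alkene.

Step 6
Reactants: 9 tetramethyl octalin ester
Product: 10 [(4aR,8aS)-2,5,5,8a-tetramethyl-3,4,4a,5,6,7,8,8a-octahydronaphthalen-1-yl]methanol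
Conditions: DIBAL-H (2.5 equiv), CH2Cl2, −78 to 0 °C; Rochelle salt work-up
Reagents that add atoms: none
Why: Full 1,2-reduction of the conjugated ester by DIBAL-H gives the primary allylic alcohol, and nothing else in the molecule is reducible.

Step 7
Reactants: 10 allylic alcohol
Product: 11 (4aR,8aS)-2,5,5,8a-tetramethyl-3,4,4a,5,6,7,8,8a-octahydronaphthalene-1-carbaldehyde
Conditions: activated MnO2, CH2Cl2, rt
Reagents that add atoms: none
Why: Activated manganese dioxide oxidises allylic alcohols selectively and stops at the enal, which has no α-hydrogen and whose stereocentres lie away from any acidic position.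

Step 8
Reactants: 11 enal
Product: 12 (4aR,8aS)-1-ethenyl-2,5,5,8a-tetramethyl-3,4,4a,5,6,7,8,8a-octahydronaphthalene (9-vinyl diene)
Conditions: Ph3PCH3Br, KOt-Bu, THF, 0 °C to rt
Reagents that add atoms: methyltriphenylphosphonium bromide, C[P+](c1ccccc1)(c1ccccc1)c1ccccc1.[Br-]
Why: Wittig methylenation: the small non-stabilised ylide reaches the hindered aldehyde carbon, as is usual for β-cyclocitral-type enals, and gives the twisted 1,3-diene.

Step 9
Reactants: 13 but-2-yne-1,4-diol
Product: 14 4-(tert-butyldimethylsilyloxy)but-2-yn-1-ol
Conditions: TBSCl (1 equiv), imidazole, 13 (3 equiv), DMF, 0 °C to rt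
Reagents that add atoms: tert-butyldimethylsilyl chloride, CC(C)(C)[Si](C)(C)Cl
Why: Statistical monosilylation of a symmetrical diol used in excess; the water-soluble surplus diol is washed out and the little bis-ether is removed by chromatography.

Step 10
Reactants: 14 mono-TBS butynediol
Product: 16 (2Z)-4-(tert-butyldimethylsilyloxy)-3-iodobut-2-en-1-ol, via cyclic alkenylalanate 15 (not isolated)
Conditions: Red-Al, THF, 0 °C to rt; I2, THF, −78 to 0 °C
Reagents that add atoms: iodine, II
Why: Hydroxyl-directed trans-hydroalumination of a propargylic alcohol delivers hydride to the near and aluminium to the far alkyne carbon inside a five-membered alkoxyalanate, and iodinolysis with retention leaves iodine cis to CH2OH, i.e. the Z iodide that encodes the C13=C14 geometry.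

Step 11
Reactants: 12 9-vinyl diene; 16 (Z)-hydroxy vinyl iodide
Product: 18 (2E)-3-[(tert-butyldimethylsilyloxy)methyl]-5-[(4aR,8aS)-2,5,5,8a-tetramethyl-3,4,4a,5,6,7,8,8a-octahydronaphthalen-1-yl]pent-2-en-1-ol, via B-alkyl-9-BBN adduct 17 (not isolated)
Conditions: 9-BBN, THF, 0 °C to rt; then aq Cs2CO3, 16, PdCl2(dppf) (5 mol %), AsPh3 (cat.), DMF, rt
Reagents that add atoms: none
Why: 9-BBN hydroborates only the monosubstituted vinyl group at its terminus (the tetrasubstituted C8=C9 alkene is inert), aqueous base destroys residual B–H before the hydroxy iodide is added, and the B-alkyl Suzuki–Miyaura coupling then forms C12–C13 with retention of the iodide geometry.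

Step 12
Reactants: 18 coupled allylic alcohol
Product: 19 (2E)-3-[(tert-butyldimethylsilyloxy)methyl]-5-[(4aR,8aS)-2,5,5,8a-tetramethyl-3,4,4a,5,6,7,8,8a-octahydronaphthalen-1-yl]pent-2-enal
Conditions: activated MnO2, CH2Cl2, rt
Reagents that add atoms: none
Why: Neutral manganese dioxide oxidation touches only the free primary allylic alcohol, keeps the silyl ether and should not isomerise the trisubstituted alkene.

Step 13
Reactants: 20 ethyl 3-methylbut-2-enoate
Product: 21 ethyl 4-bromo-3-(bromomethyl)but-2-enoate
Conditions: NBS (2.1 equiv), AIBN (cat.), PhCF3, reflux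
Reagents that add atoms: N-bromosuccinimide, O=C1CCC(=O)N1Br
Why: Wohl–Ziegler bromination: each of the two allylic methyl groups takes up one bromine, since a CH2Br group is deactivated towards a second hydrogen abstraction relative to the remaining CH3.

Step 14
Reactants: 21 dibromo ester
Product: 22 4-(bromomethyl)furan-2(5H)-one
Conditions: neat, 140–150 °C, volatile distilled off
Reagents that add atoms: none
Why: Thermal dealkylative lactonisation: one CH2Br group is necessarily cis to the ester, whose carbonyl oxygen displaces bromide (5-exo-tet) before bromide removes the ethyl group from the oxonium ion.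

Step 15
Reactants: 22 4-(bromomethyl)furan-2(5H)-one
Product: 23 diethyl (5-oxo-2,5-dihydrofuran-3-yl)methylphosphonate
Conditions: P(OEt)3 (1.2 equiv), toluene, reflux
Reagents that add atoms: triethyl phosphite, CCOP(OCC)OCC
Why: Michaelis–Arbuzov reaction of a primary allylic bromide with triethyl phosphite, driven by loss of a volatile alkyl halide.

Step 16
Reactants: 19 enal; 23 butenolide phosphonate
Product: 25 TBS ether of the target (13E,15E), via lithiated phosphonate 24 (not isolated)
Conditions: LiHMDS (1.05 equiv), THF, −78 °C; then 19, −78 to 0 °C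
Reagents that add atoms: none
Why: Horner–Wadsworth–Emmons olefination: the phosphonate carbanion, stabilised by vinylogy with the lactone carbonyl, adds reversibly to the enal, so the thermodynamically preferred E C15=C16 alkene should result while the C13=C14 geometry is untouched at low temperature.

Step 17
Reactants: 25 TBS ether of the target
Product: 26 target, 4-[(1E,3E)-4-(hydroxymethyl)-6-[(4aR,8aS)-2,5,5,8a-tetramethyl-3,4,4a,5,6,7,8,8a-octahydronaphthalen-1-yl]hexa-1,3-dien-1-yl]furan-2(5H)-one
Conditions: HF·pyridine, pyridine, THF, 0 °C to rt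
Reagents that add atoms: none
Why: Fluoride-driven cleavage of the primary TBS ether under weakly acidic, buffered conditions spares the base-sensitive butenolide and the conjugated triene.

Compound list
1 | nerol, (2Z)-3,7-dimethylocta-2,6-dien-1-ol | CC(C)=CCC/C(C)=C\CO | starting material
2 | neryl bromide | CC(C)=CCC/C(C)=C\CBr | intermediate
3 | methyl acetoacetate | CC(=O)CC(=O)OC | starting material
4 | sodium lithium dianion of methyl acetoacetate (not isolated) | [Li+].[Na+].[CH2-]C(=O)[CH-]C(=O)OC | intermediate
5 | methyl (6Z)-7,11-dimethyl-3-oxododeca-6,10-dienoate | CC(C)=CCC/C(C)=C\CCC(=O)CC(=O)OC | intermediate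
6 | cis-fused bicyclic β-keto ester, enol form, (5R,10S) | OC1=C(C(=O)OC)[C@@]2(C)CCCC(C)(C)[C@H]2CC1 | intermediate
7 | sodium enolate of 6 (not isolated) | [Na+].[O-]C1=C(C(=O)OC)[C@@]2(C)CCCC(C)(C)[C@H]2CC1 | intermediate
8 | enol triflate of 6 | FC(F)(F)S(=O)(=O)OC1=C(C(=O)OC)[C@@]2(C)CCCC(C)(C)[C@H]2CC1 | intermediate
9 | methyl ester with C8 methyl and C8=C9 alkene | CC1=C(C(=O)OC)[C@@]2(C)CCCC(C)(C)[C@H]2CC1 | intermediate
10 | C11 allylic alcohol | CC1=C(CO)[C@@]2(C)CCCC(C)(C)[C@H]2CC1 | intermediate
11 | C11 enal | CC1=C(C=O)[C@@]2(C)CCCC(C)(C)[C@H]2CC1 | intermediate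
12 | cis-fused 9-vinyl diene | CC1=C(C=C)[C@@]2(C)CCCC(C)(C)[C@H]2CC1 | intermediate
13 | but-2-yne-1,4-diol | OCC#CCO | starting material
14 | 4-(tert-butyldimethylsilyloxy)but-2-yn-1-ol | OCC#CCO[Si](C)(C)C(C)(C)C | intermediate
15 | sodium cyclic alkenyl(alkoxy)alanate (not isolated) | [Na+].COCCO[Al-]1(OCCOC)OCC=C1CO[Si](C)(C)C(C)(C)C | intermediate
16 | (2Z)-4-(tert-butyldimethylsilyloxy)-3-iodobut-2-en-1-ol | OC/C=C(\I)CO[Si](C)(C)C(C)(C)C | intermediate
17 | C12 B-alkyl-9-BBN adduct of 12 (not isolated) | CC1=C(CCB3C4CCCC3CCC4)[C@@]2(C)CCCC(C)(C)[C@H]2CC1 | intermediate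
18 | coupled (13E) allylic alcohol | CC1=C(CC/C(=C\CO)CO[Si](C)(C)C(C)(C)C)[C@@]2(C)CCCC(C)(C)[C@H]2CC1 | intermediate
19 | (13E) C15 enal | CC1=C(CC/C(=C\C=O)CO[Si](C)(C)C(C)(C)C)[C@@]2(C)CCCC(C)(C)[C@H]2CC1 | intermediate
20 | ethyl 3-methylbut-2-enoate | CC(C)=CC(=O)OCC | starting material
21 | ethyl 4-bromo-3-(bromomethyl)but-2-enoate | CCOC(=O)C=C(CBr)CBr | intermediate
22 | 4-(bromomethyl)furan-2(5H)-one | BrCC1=CC(=O)OC1 | intermediate
23 | diethyl (5-oxo-2,5-dihydrofuran-3-yl)methylphosphonate | CCOP(=O)(CC1=CC(=O)OC1)OCC | intermediate
24 | lithiated phosphonate (not isolated) | [Li+].CCOP(=O)([CH-]C1=CC(=O)OC1)OCC | intermediate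
25 | TBS ether of the target | CC1=C(CC/C(=C\C=C\C2=CC(=O)OC2)CO[Si](C)(C)C(C)(C)C)[C@@]2(C)CCCC(C)(C)[C@H]2CC1 | intermediate
26 | CNP0232848.3 | CC1=C(CC/C(=C\C=C\C2=CC(=O)OC2)CO)[C@@]2(C)CCCC(C)(C)[C@H]2CC1 | target

Total step count: 17.
Longest linear sequence: 12 steps from nerol (steps 1–8, 11, 12, 16, 17).

Steps most likely to fail

1. Step 3.
- **Risk:** A stepwise cation pathway could erode the Z-to-cis transfer. The cascade could stop after ring A through proton loss. Capture could run through the ketone oxygen. Enantioface discrimination could be weak if the keto ester binds the acid outside the pocket.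
- **Fallback (known chemistry, resolution in place of asymmetric catalysis):** Setting out from 5, stoichiometric tin(IV) chloride in CH2Cl2 at 0 °C would give the racemic cis-fused keto ester F1, any trans-fused material being removed by chromatography. Condensation with (R)-1-phenylethylamine (cat. TsOH, toluene, water removal) converts it into two hydrogen-bonded diastereomers, the (5R,10S)-enamino ester F2 and the (5S,10R)-enamino ester F3. These are separated by crystallisation or chromatography. Mild hydrolysis of F2 (aqueous acetic acid, THF, rt) comes back to the route at 6 as a single enantiomer.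

2. Step 11.
- **Risk:** Transmetalation of the bulky homoallylic borane could be slow, letting protodeboronation, β-hydride elimination or reduction of the iodide take over.
- **Fallback (carbonyl olefination in place of cross-coupling):** Setting out from 12, hydroboration as before (17) followed by alkaline hydrogen peroxide gives the primary alcohol F4. Iodination (I2, PPh3, imidazole) gives the homoallylic iodide F5. Iodine–lithium exchange (t-BuLi, Et2O–pentane, −78 °C) and acylation with 2-(tert-butyldimethylsilyloxy)-N-methoxy-N-methylacetamide give the α-silyloxy ketone F6. A Wittig reaction with Ph3P=CHCO2Et in hot toluene, a reaction type known to place the ester trans to an alkoxymethyl group, gives the (E)-enoate F7. DIBAL-H reduction comes back to the route at 18.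

3. Step 16.
- **Risk:** Deprotonation could occur at the ring CH2 instead of the exocyclic carbon. The butenolide could degrade under base. E selectivity could be incomplete, or the C13=C14 geometry could be scrambled.
- **Fallback (cross-coupling in place of olefination):** Setting out from 19, a Takai–Utimoto-type boryl-olefination (Cl2CHBpin, CrCl2, LiI, THF, rt) would give the (E)-dienyl pinacol boronate F8. Suzuki–Miyaura coupling with commercial 4-bromofuran-2(5H)-one (Pd(PPh3)4, KF, toluene–water) forms C16–C17 and comes back to the route at 25.

Further compounds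
F1 | step 3 | racemic cis-fused bicyclic β-keto ester (both enantiomers, enol form) | OC1=C(C(=O)OC)[C@@]2(C)CCCC(C)(C)[C@H]2CC1.OC1=C(C(=O)OC)[C@]2(C)CCCC(C)(C)[C@@H]2CC1
F2 | step 3 | (5R,10S)-enamino ester of (R)-1-phenylethylamine | C[C@@H](NC1=C(C(=O)OC)[C@@]2(C)CCCC(C)(C)[C@H]2CC1)c1ccccc1
F3 | step 3 | (5S,10R)-enamino ester of (R)-1-phenylethylamine | C[C@@H](NC1=C(C(=O)OC)[C@]2(C)CCCC(C)(C)[C@@H]2CC1)c1ccccc1
F4 | step 11 | C12 primary alcohol, 2-[(4aR,8aS)-2,5,5,8a-tetramethyl-octahydronaphthalen-1-yl]ethanol | CC1=C(CCO)[C@@]2(C)CCCC(C)(C)[C@H]2CC1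
F5 | step 11 | C12 primary iodide | CC1=C(CCI)[C@@]2(C)CCCC(C)(C)[C@H]2CC1
F6 | step 11 | C13 α-silyloxy ketone | CC1=C(CCC(=O)CO[Si](C)(C)C(C)(C)C)[C@@]2(C)CCCC(C)(C)[C@H]2CC1
F7 | step 11 | ethyl (13E)-enoate | CC1=C(CC/C(=C\C(=O)OCC)CO[Si](C)(C)C(C)(C)C)[C@@]2(C)CCCC(C)(C)[C@H]2CC1
F8 | step 16 | (13E,15E)-dienyl pinacol boronate | CC1=C(CC/C(=C\C=C\B3OC(C)(C)C(C)(C)O3)CO[Si](C)(C)C(C)(C)C)[C@@]2(C)CCCC(C)(C)[C@H]2CC1
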